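The ratio in which left-handed and right-handed product form at each moment is the number to follow in these flasks, which differ in temperature.

    reagent + catalyst + left-handed substrate → catalyst + left-handed product (k1 = 40.9 M⁻² min⁻¹, Ea1 = 47.0 kJ mol⁻¹)
    reagent + catalyst + right-handed substrate → catalyst + right-handed product (k2 = 24.4 M⁻² min⁻¹, Ea2 = 61.0 kJ mol⁻¹)
    left-handed substrate ⇌ right-handed substrate (k3 = 0.0130 min⁻¹, Ea3 = 113 kJ mol⁻¹)
    2 reagent → self-condensation product (k4 = 0.166 M⁻¹ min⁻¹, Ea4 = 56.0 kJ mol⁻¹)
    precatalyst → catalyst (k5 = 1.09 min⁻¹, Ea5 = 84.0 kJ mol⁻¹)
    (constants at 60 °C)

| flask | left-handed substrate | reagent | precatalyst | right-handed substrate | time | remark | temperature |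
|---|---|---|---|---|---|---|---|
| west | 0.20 M | 0.500 M | 1.2 mM | 0.20 M | 1.0 h | at 35 °C until 40 min, from then on at 85 °C |  |
| north-west | 0.20 M | 0.500 M | 1.2 mM | 0.20 M | 1.0 h |  | 85 °C |
| south | 0.20 M | 0.500 M | 1.2 mM | 0.20 M | 1.0 h |  | 60 °C |
| south-west | 0.20 M | 0.500 M | 1.2 mM | 0.20 M | 1.0 h |  | 35 °C |

- catalyst is single-handed; left-handed substrate and right-handed substrate are mirror images of each other, charged as a racemate, each of them at the stated concentration
- a doubled species enters its step squared and goes two at a time
- constants are those at 60 °C; use the activation energies for any other temperature
- an excess is below zero if the other one leads

* the flask that comes out highest in excess of left-handed product over right-handed product, or "all alike" when all lie within 1.5 percentage points (west / north-west / south / south-west / all alike)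
* excess of left-handed product over right-handed product at the end, west
* excess of left-handed product over right-handed product at the end, north-west
* excess of left-handed product over right-handed product at the end, south
* excess of left-handed product over right-handed product at the end, south-west

The steps to left-handed and right-handed product both run on reagent and catalyst, so c(reagent) and c(catalyst) cancel from the ratio of their rates. What stays is the ratio of the two constants times c(left-handed substrate)/c(right-handed substrate). The self-condensation and the slow release of catalyst from precatalyst therefore do not stand in this ratio at any given moment, but they change how much product forms, and so they reach it through c(left-handed substrate)/c(right-handed substrate) and, in west, through the split between product made cold and product made hot. The substrates are charged equal, so the product ratio starts at the selectivity factor, the constant of the left-handed step over that of the right-handed step at the flask's temperature. At 35 °C this is 2.53.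

The right-handed step has the higher barrier, so heat wears the factor down: it is 1.68 at 60 °C and 1.18 at 85 °C, and the constants meet at 97.9 °C. The excess is the factor less one over the factor plus one. That gives 8.17% for north-west, 25.3% for south and 43.3% for south-west.

But the substrate ratio can drift. In north-west the substrates relax toward each other with a half-life of 1.55 min, far shorter than the 1.0 h run, so they stay level and the figure should stand. In south-west the half-life is 12.2 h, so the left-handed substrate is not refilled and the excess should end a little under its figure. West makes product cold, then hot, so its excess must fall between those of south-west and north-west. This reckoning stops at that bracket, and with west scored at the midpoint, it puts south-west highest.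

The forecast, treating each flask as “a race between product formation, reagent loss by self-condensation, and racemisation”, named south-west highest, with 18.8% for west, 7.9% for north-west, 23.6% for south and 41.5% for south-west.

South-west ends highest at 41.5%, with west at 18.8%, north-west at 7.93% and south at 23.5%. At the end of south-west, 86% of the left-handed substrate and 94% of the right-handed substrate remain, and left-handed product stands to right-handed product as 2.42, against the factor of 2.53. A flask like south-west kept at 20 °C has a factor of 3.34, which reckons to an excess of 53.9%, and that flask ends at 53.4%.

The constants used here were chosen freely.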